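**Plan**

1. The retrosynthesis first cuts the depside bond between the ring B carbonyl carbon and the C4 oxygen of ring A, after masking the 4'-hydroxyl of ring B as an allyl ether.
2. Ring A is a hexasubstituted resorcinol monoester with C2–OH, C3–CH3 and C4–O in a row. These three atoms map onto the ketene carbonyl carbon, the methyl-bearing alkyne carbon and the oxygen-bearing alkyne carbon of a vinylketene/ynol ether benzannulation, so ring A is cut at C1–C2, C2–C3 and C4–C5.
3. Forward, part 1: a Wittig reaction and a diazo transfer give the α'-diazo enone; an ester-derived ynolate is O-silylated to the siloxypropyne.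
4. Forward, part 2: photochemical benzannulation closes ring A with the two oxygens already differentiated (free OH at C2, silyl ether at C4).
5. Ring B is not built. It comes from commercial methyl 2,4-dihydroxy-3,6-dimethylbenzoate by chlorination, 4-O-allylation, 2-O-methylation and saponification; esterification joins the rings and deallylation ends the route.
6. Stereochemistry: the target is achiral and has no stereogenic element; the E-alkene of the precursors disappears on aromatization.

Key step: step 5

Remark: no stereocontrol is needed anywhere. Methyl glyoxylate is assumed to be used as the commercial reagent, distilled to the monomer just before use.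

**Route**

Step 1
Reactants: 1 2-bromopentan-3-one; 2 triphenylphosphine
Product: 4 2-(triphenylphosphoranylidene)pentan-3-one, via phosphonium bromide 3 (not isolated)
Conditions: toluene, 90 °C; then 2 M NaOH, CH2Cl2/H2O, rt
Reagents that add atoms: none
Why: SN2 quaternization of the phosphine by the α-bromo ketone, then deprotonation of the acidic C–H between phosphorus and carbonyl, is the routine preparation of a keto-stabilized Wittig ylide.

Step 2
Reactants: 4 2-(triphenylphosphoranylidene)pentan-3-one; 5 methyl glyoxylate
Product: 6 methyl (E)-3-methyl-4-oxohex-2-enoate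
Conditions: CH2Cl2, 0 °C → rt
Reagents that add atoms: none
Why: Wittig olefination of a highly electrophilic aldehyde by a keto-stabilized α-methyl ylide should give the E-trisubstituted alkene (ester trans to the propanoyl group) as is usual for stabilized ylides, and because the ethyl ketone arrives preformed in the ylide no choice between two ketone carbonyls has to be made.

Step 3
Reactants: 6 methyl (E)-3-methyl-4-oxohex-2-enoate
Product: 8 methyl (E)-5-diazo-3-methyl-4-oxohex-2-enoate, via trifluoroacetyl diketone 7 (not isolated)
Conditions: LiN(SiMe3)2, THF, −78 °C; CF3CO2CH2CF3, −78 °C; then MsN3, Et3N, H2O, MeCN, rt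
Reagents that add atoms: methanesulfonyl azide, CS(=O)(=O)N=[N+]=[N-]
Why: Detrifluoroacetylative diazo transfer, in which the most acidic C–H bonds (the CH2 of the ethyl ketone) are removed by adding 6 to the amide base so that enolate never meets free enone, the enolate is trifluoroacetylated in a Claisen condensation, and diketone 7 undergoes Regitz diazo transfer with loss of the trifluoroacetyl group; 8 should be kept cold, dilute and dark because its electron-poor alkene is a potential dipolarophile.

Step 4
Reactants: 9 ethyl acetate; 10 triisopropylsilyl chloride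
Product: 13 1-(triisopropylsilyloxy)prop-1-yne, via dibromo enolate 11 (not isolated), via lithium ynolate 12 (not isolated)
Conditions: CH2Br2, lithium 2,2,6,6-tetramethylpiperidide, THF, −78 °C; 9; LiN(SiMe3)2; n-BuLi, −78 °C → rt; then i-Pr3SiCl (excess), −78 °C → rt
Reagents that add atoms: dibromomethane, BrCBr
Why: Kowalski ester homologation intercepted at the ynolate, in which LiCHBr2 adds to the ester, dibromo enolate 11 undergoes bromine–lithium exchange and a carbenoid 1,2-shift to lithium propynolate 12, and the bulky chlorosilane silylates 12 on oxygen to give the siloxyalkyne instead of a C-silyl ketene.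

Step 5
Reactants: 8 methyl (E)-5-diazo-3-methyl-4-oxohex-2-enoate; 13 1-(triisopropylsilyloxy)prop-1-yne
Product: 18 methyl 2-hydroxy-3,5,6-trimethyl-4-(triisopropylsilyloxy)benzoate, via vinylketene 14 (not isolated), via vinylcyclobutenone 15 (not isolated), via dienylketene 16 (not isolated), via cyclohexadienone 17 (not isolated)
Conditions: hν (254 nm, low-pressure Hg lamps, Vycor), 13 (1.5 equiv), degassed ClCH2CH2Cl, rt; then 80 °C
Reagents that add atoms: none
Why: Irradiation expels N2 from 8 with 1,2-shift of the alkenyl group (photochemical Wolff rearrangement) to give vinylketene 14, and the methyl-bearing carbon of ynol ether 13 bonds to the ketene carbonyl carbon (C2–C3) while the oxygen-bearing carbon bonds to the ketene α-carbon (C4–C5), giving 4-alkenylcyclobutenone 15. A 4π electrocyclic opening of 15 gives dienylketene 16, whose 6π electrocyclization forms C1–C2 and closes ring A as cyclohexadienone 17, which enolizes to phenol 18 under the drive of aromaticity and the hydrogen bond to the ester. The closest known reaction is the Danheiser benzannulation in its photochemical Wolff variant with siloxyalkynes, which delivers resorcinol monosilyl ethers. The transient four-membered ring closes by ketene–alkyne (2+2) cycloaddition and the six-membered ring A by 6π electrocyclization; no stereocentre is formed in the product, the racemic quaternary carbon of 15 being consumed. Two selectivities are needed: alkenyl migration rather than 1,2-hydride shift from the methyl group on the diazo carbon, which direct photolysis should favour, and the (2+2) regiochemistry, which is fixed by the match of the electrophilic ketene carbon with the nucleophilic methyl-bearing carbon of the ynol ether and is what places the silyl ether at C4 and the free hydroxyl at C2. The alkene geometry need not survive irradiation because either isomer of 16 closes onto the same carbon, which then aromatizes, and the chelated, flanked phenol of 18 should be a poor trap for residual ketene.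

Step 6
Reactants: 18 methyl 2-hydroxy-3,5,6-trimethyl-4-(triisopropylsilyloxy)benzoate
Product: 19 methyl 2,4-dihydroxy-3,5,6-trimethylbenzoate
Conditions: Bu4NF, AcOH, THF, 0 °C
Reagents that add atoms: none
Why: Fluoride-induced cleavage of an aryl silyl ether, driven by the Si–F bond and fast even for a flanked phenol, with acetic acid buffering so that the phenoxide is protonated at once and the methyl ester and electron-rich ring are not exposed to base.

Step 7
Reactants: 20 methyl 2,4-dihydroxy-3,6-dimethylbenzoate
Product: 21 methyl 3-chloro-4,6-dihydroxy-2,5-dimethylbenzoate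
Conditions: SO2Cl2 (1.05 equiv), Et2O, 0 °C → rt
Reagents that add atoms: sulfuryl chloride, O=S(=O)(Cl)Cl
Why: Electrophilic aromatic chlorination at the single unsubstituted ring carbon, which is ortho to one hydroxyl and para to the other, so that one equivalent of sulfuryl chloride at low temperature should stop at the monochloride.

Step 8
Reactants: 21 methyl 3-chloro-4,6-dihydroxy-2,5-dimethylbenzoate
Product: 22 methyl 4-(allyloxy)-3-chloro-6-hydroxy-2,5-dimethylbenzoate
Conditions: allyl bromide (1.05 equiv), K2CO3, acetone, reflux
Reagents that add atoms: allyl bromide, C=CCBr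
Why: Williamson ether synthesis that should take only the hydroxyl para to the ester, which is the more acidic and is not tied up in the hydrogen bond to the ester carbonyl that deactivates the ortho hydroxyl.

Step 9
Reactants: 22 methyl 4-(allyloxy)-3-chloro-6-hydroxy-2,5-dimethylbenzoate
Product: 23 methyl 4-(allyloxy)-3-chloro-6-methoxy-2,5-dimethylbenzoate
Conditions: MeI (excess), K2CO3, DMF, 50 °C
Reagents that add atoms: iodomethane, CI
Why: Williamson O-methylation of the remaining chelated phenol, which needs a polar aprotic solvent, excess iodomethane and mild heating but meets no competing nucleophile.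

Step 10
Reactants: 23 methyl 4-(allyloxy)-3-chloro-6-methoxy-2,5-dimethylbenzoate
Product: 24 4-(allyloxy)-3-chloro-6-methoxy-2,5-dimethylbenzoic acid
Conditions: KOH, DMSO/H2O (4:1), 80 °C; acidic work-up (2 M HCl)
Reagents that add atoms: potassium hydroxide, [K+].[OH-]
Why: Saponification of a di-ortho-substituted benzoate by poorly solvated hydroxide in aqueous DMSO (BAc2 hydrolysis), conditions that an aryl allyl ether, an aryl methyl ether and an unactivated aryl chloride should survive.

Step 11
Reactants: 19 methyl 2,4-dihydroxy-3,5,6-trimethylbenzoate; 24 4-(allyloxy)-3-chloro-6-methoxy-2,5-dimethylbenzoic acid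
Product: 26 3-hydroxy-4-(methoxycarbonyl)-2,5,6-trimethylphenyl 4-(allyloxy)-3-chloro-6-methoxy-2,5-dimethylbenzoate, via mixed anhydride 25 (not isolated)
Conditions: (CF3CO)2O, toluene, rt
Reagents that add atoms: none
Why: Trifluoroacetic anhydride-mediated esterification, in which mixed anhydride 25 ionizes to an acylium ion stabilized by the ortho-methoxy and para-allyloxy groups that is small and reactive enough to be captured by the flanked C4 hydroxyl of 19, while the C2 hydroxyl stays locked in its hydrogen bond to the ester, as is usual in depside syntheses from di-ortho-substituted acids and hindered phenols.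

Step 12
Reactants: 26 3-hydroxy-4-(methoxycarbonyl)-2,5,6-trimethylphenyl 4-(allyloxy)-3-chloro-6-methoxy-2,5-dimethylbenzoate
Product: 27 3-hydroxy-4-(methoxycarbonyl)-2,5,6-trimethylphenyl 3-chloro-4-hydroxy-6-methoxy-2,5-dimethylbenzoate (CNP0121273.0)
Conditions: Pd(PPh3)4 (5 mol %), morpholine, THF, rt
Reagents that add atoms: none
Why: Tsuji–Trost deallylation, in which zerovalent palladium ionizes the aryl allyl ether to a π-allyl complex and the phenoxide and morpholine removes the allyl group, under neutral conditions in which the aryl chloride does not undergo oxidative addition and neither the hindered aryl ester nor the methyl ester is attacked.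

**Compound list**

1 | 2-bromopentan-3-one (racemic) | CCC(=O)C(C)Br | starting material
2 | triphenylphosphine | c1ccc(cc1)P(c1ccccc1)c1ccccc1 | starting material
3 | (3-oxopentan-2-yl)triphenylphosphonium bromide (racemic) | CCC(=O)C(C)[P+](c1ccccc1)(c1ccccc1)c1ccccc1.[Br-] | intermediate
4 | 2-(triphenylphosphoranylidene)pentan-3-one | CCC(=O)C(C)=P(c1ccccc1)(c1ccccc1)c1ccccc1 | intermediate
5 | methyl glyoxylate (methyl 2-oxoacetate) | COC(=O)C=O | starting material
6 | methyl (E)-3-methyl-4-oxohex-2-enoate | CCC(=O)/C(C)=C/C(=O)OC | intermediate
7 | methyl (E)-7,7,7-trifluoro-3,5-dimethyl-4,6-dioxohept-2-enoate (racemic) | COC(=O)/C=C(\C)C(=O)C(C)C(=O)C(F)(F)F | intermediate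
8 | methyl (E)-5-diazo-3-methyl-4-oxohex-2-enoate | COC(=O)/C=C(\C)C(=O)C(C)=[N+]=[N-] | intermediate
9 | ethyl acetate | CCOC(C)=O | starting material
10 | triisopropylsilyl chloride | CC(C)[Si](Cl)(C(C)C)C(C)C | starting material
11 | lithium 1,1-dibromoprop-1-en-2-olate | CC([O-])=C(Br)Br.[Li+] | intermediate
12 | lithium prop-1-yn-1-olate | CC#C[O-].[Li+] | intermediate
13 | 1-(triisopropylsilyloxy)prop-1-yne | CC#CO[Si](C(C)C)(C(C)C)C(C)C | intermediate
14 | methyl (2E)-3,4-dimethyl-5-oxopenta-2,4-dienoate (vinylketene) | COC(=O)/C=C(\C)C(C)=C=O | intermediate
15 | methyl (E)-3-[1,3-dimethyl-4-oxo-2-(triisopropylsilyloxy)cyclobut-2-en-1-yl]but-2-enoate (racemic) | COC(=O)/C=C(\C)C1(C)C(=O)C(C)=C1O[Si](C(C)C)(C(C)C)C(C)C | intermediate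
16 | methyl (2E,4E)-3,4,6-trimethyl-7-oxo-5-(triisopropylsilyloxy)hepta-2,4,6-trienoate (dienylketene) | COC(=O)/C=C(\C)/C(C)=C(O[Si](C(C)C)(C(C)C)C(C)C)\C(C)=C=O | intermediate
17 | methyl 2,3,5-trimethyl-6-oxo-4-(triisopropylsilyloxy)cyclohexa-2,4-diene-1-carboxylate (racemic) | COC(=O)C1C(C)=C(C)C(O[Si](C(C)C)(C(C)C)C(C)C)=C(C)C1=O | intermediate
18 | methyl 2-hydroxy-3,5,6-trimethyl-4-(triisopropylsilyloxy)benzoate | COC(=O)c1c(C)c(C)c(O[Si](C(C)C)(C(C)C)C(C)C)c(C)c1O | intermediate
19 | methyl 2,4-dihydroxy-3,5,6-trimethylbenzoate | COC(=O)c1c(C)c(C)c(O)c(C)c1O | intermediate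
20 | methyl 2,4-dihydroxy-3,6-dimethylbenzoate | COC(=O)c1c(C)cc(O)c(C)c1O | starting material
21 | methyl 3-chloro-4,6-dihydroxy-2,5-dimethylbenzoate | COC(=O)c1c(C)c(Cl)c(O)c(C)c1O | intermediate
22 | methyl 4-(allyloxy)-3-chloro-6-hydroxy-2,5-dimethylbenzoate | COC(=O)c1c(C)c(Cl)c(OCC=C)c(C)c1O | intermediate
23 | methyl 4-(allyloxy)-3-chloro-6-methoxy-2,5-dimethylbenzoate | COC(=O)c1c(C)c(Cl)c(OCC=C)c(C)c1OC | intermediate
24 | 4-(allyloxy)-3-chloro-6-methoxy-2,5-dimethylbenzoic acid | OC(=O)c1c(C)c(Cl)c(OCC=C)c(C)c1OC | intermediate
25 | 4-(allyloxy)-3-chloro-6-methoxy-2,5-dimethylbenzoic trifluoroacetic anhydride | COc1c(C)c(OCC=C)c(Cl)c(C)c1C(=O)OC(=O)C(F)(F)F | intermediate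
26 | 3-hydroxy-4-(methoxycarbonyl)-2,5,6-trimethylphenyl 4-(allyloxy)-3-chloro-6-methoxy-2,5-dimethylbenzoate | COC(=O)c1c(C)c(C)c(OC(=O)c2c(C)c(Cl)c(OCC=C)c(C)c2OC)c(C)c1O | intermediate
27 | 3-hydroxy-4-(methoxycarbonyl)-2,5,6-trimethylphenyl 3-chloro-4-hydroxy-6-methoxy-2,5-dimethylbenzoate | COC(=O)c1c(C)c(C)c(OC(=O)c2c(C)c(Cl)c(O)c(C)c2OC)c(C)c1O | target

**Step count**

Total: 12 steps. Longest linear sequence: 7 steps (steps 1, 2, 3, 5, 6, 11, 12).

**Steps most likely to fail**

Step 5. The carbene formed on loss of N2 may undergo a 1,2-hydride shift from the methyl group on the diazo carbon instead of the Wolff rearrangement. The ketene may also be lost to dimerization or to acylation of the product phenol, and the enoate may absorb light competitively. In that case ring A would be made by substitution of an existing arene instead of de novo construction. Setting out from 20, Rieche formylation (Cl2CHOMe, TiCl4, CH2Cl2, 0 °C) at the one free ring carbon should give methyl 3-formyl-4,6-dihydroxy-2,5-dimethylbenzoate F1. Ionic hydrogenation of the aldehyde (Et3SiH, CF3CO2H, rt) would then turn the formyl group into the third methyl group. This comes back to the route at 19, so step 6 is no longer needed.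

Step 11. Capture of the acylium ion by a phenol flanked by two methyl groups may be too slow, so that the mixed anhydride accumulates or the phenol is only trifluoroacetylated, or acylation may stray to the chelated hydroxyl. The coupling would then be changed to a preformed acyl chloride and a preformed phenoxide. Setting out from 24, oxalyl chloride with catalytic DMF in CH2Cl2 should give 4-(allyloxy)-3-chloro-6-methoxy-2,5-dimethylbenzoyl chloride F2. One equivalent of NaH in THF would convert 19 into sodium 3-hydroxy-4-(methoxycarbonyl)-2,5,6-trimethylphenoxide F3 at the more acidic C4 oxygen. The two would be combined in THF at 0 °C → 50 °C, coming back to the route at 26.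

Step 4. LiCHBr2 may enolize ethyl acetate instead of adding to it, the carbenoid rearrangement may be incomplete, and the ynol ether may hydrolyse during isolation. The ynolate would then be made by oxidation of an acetylide instead of homologation of an ester. Commercial 1-propynyllithium in THF at −78 °C → 0 °C would be treated with lithium tert-butyl peroxide F4, made in the flask from anhydrous t-BuOOH and LiN(SiMe3)2, which transfers oxygen to the acetylide carbon and gives the same ynolate 12. The fallback sets out from 10, which silylates 12 on oxygen, and comes back to the route at 13.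

**Further compounds**

F1 | step 5 | methyl 3-formyl-4,6-dihydroxy-2,5-dimethylbenzoate | COC(=O)c1c(C)c(C=O)c(O)c(C)c1O
F2 | step 11 | 4-(allyloxy)-3-chloro-6-methoxy-2,5-dimethylbenzoyl chloride | COc1c(C)c(OCC=C)c(Cl)c(C)c1C(Cl)=O
F3 | step 11 | sodium 3-hydroxy-4-(methoxycarbonyl)-2,5,6-trimethylphenoxide | COC(=O)c1c(C)c(C)c([O-])c(C)c1O.[Na+]
F4 | step 4 | lithium tert-butyl peroxide | CC(C)(C)O[O-].[Li+]
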